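The data stem from a simulated flask for substances that don't exist.

Watch the early readings first. At 15.0 min in the alpha run, catalyst intermediate A and catalyst intermediate B read 1 % and 0 %, against a scatter of 1.5 percentage points. The catalyst charged in the beta run is 0.395 % of its substrate, so read those columns as scatter and follow substrate.

| flask | substrate | free catalyst | remark | time |
|---|---|---|---|---|
| alpha | 2 M | 4.6 mM | run made earlier |  |
| zeta | 2 M | 7.3 mM | run made earlier |  |
| beta | 2 M | 7.9 mM | run made earlier |  |
| north | 2.0 M | 4.4 mM |  | 4.0 h |
| south-east | 2.0 M | 11 mM |  | 4.0 h |

| run | time / min | substrate / % | catalyst intermediate A / % | product / % | catalyst intermediate B / % |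
|---|---|---|---|---|---|
| alpha | 15.0 | 99 | 1 | 1 | 0 |
| alpha | 40.0 | 92 | 0 | 9 | 0 |
| alpha | 80.0 | 90 | 1 | 11 | 0 |
| alpha | 120 | 84 | 0 | 15 | 1 |
| zeta | 30.0 | 92 | 0 | 8 | 1 |
| zeta | 60.0 | 89 | 2 | 16 | 1 |
| zeta | 90.0 | 80 | 1 | 18 | 0 |
| zeta | 120 | 76 | 0 | 27 | 0 |
| beta | 30.0 | 92 | 1 | 4 | 1 |
| beta | 60.0 | 88 | 0 | 14 | 0 |
| beta | 90.0 | 78 | 0 | 23 | 0 |
| beta | 120 | 72 | 1 | 28 | 0 |

(readings scatter by 1.5 percentage points)



- which of these there is most of at the end, counted by the substrate in it, north (catalyst intermediate B / catalyst intermediate A / product / substrate)
- which of these there is most of at the end, counted by the substrate in it, south-east (catalyst intermediate B / catalyst intermediate A / product / substrate)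
- amount of the one of these that there is most of at the end, in percent of the substrate charged, north
- amount of the one of these that there is most of at the end, in percent of the substrate charged, south-east

Now climb to the slower rung. Multiply catalyst charged by time to get the dose. Then take the halving dose, the dose that halves the substrate if substrate falls pseudo-first-order. Read singly at the last readings, alpha gives 36.6 mM·h, zeta 36.9 mM·h and beta 33.3 mM·h. Those are close, so pool them: 35.3 mM·h.

Divide by catalyst for the halving time of each flask. South-east's 3.21 h is shorter than the asked 4.0 h, and north's 8.03 h is longer. So I expect north to end with substrate leading and south-east with product leading.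

My reckoning gives north 70.8 % substrate and south-east 57.8 % product. I commit to the curve, not a straight line, because beta stops at 72 % substrate and south-east's dose of 44.0 mM·h runs past beta's 15.8 mM·h.

The forecast says substrate at 70 % in north and product at 71 % in south-east, noting that “the noise cannot exclude first order”. On south-east I stand 13 points lower.

The flask gives substrate at 69.7 % in north and product at 60.5 % in south-east.

    substrate + free catalyst ⇌ catalyst intermediate A (K = 1.30 M⁻¹, k = 73.0 M⁻¹ h⁻¹)
    catalyst intermediate A ⇌ catalyst intermediate B (K = 34.0, k = 100 h⁻¹)
    catalyst intermediate B → free catalyst + product (k = 290 h⁻¹)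
    2 catalyst intermediate A ⇌ resting dimer (K = 260 M⁻¹, k = 51.0 M⁻¹ h⁻¹)

South-east's product lands 2.7 points above the halving-dose figure and 10 points below the forecast. Watch the resting dimer, an off-cycle resting state, which holds 22.8 % of the catalyst charged in south-east at 4.00 h. With it struck out, south-east gives 69.0 % product instead of 60.5 %. South-east stands above north because of the difference in free catalyst: without that difference, its product falls from 60.5 % to 30.2 %. Carry the halving dose to a neighbour of south-east charged with 6.60 mM of free catalyst, all else held: it gives 59.5 % substrate left, and that flask keeps 57.9 %.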